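**Plan**

- Feature: in the 1,2-dioxane (O1, O2, C3–C6), C6 carries methyl, O1 and a chain that starts with two CH2 groups. This is the pattern left when a 2-methyl-2-alkyloxetane is opened at its quaternary carbon. C3 (methyl, O2, acid chain) is the tertiary carbon of an epoxide opened by H2O2.
- Cuts, in retrosynthetic order: the ester; C8–C9 of the phenyloctyl chain (Wittig); the Cα–Cβ bond of the acid chain at a C3 aldehyde (Wittig after glycol cleavage); C6–O1 (oxetane opening); C3–O2 (epoxide perhydrolysis); then back to (2E,6E)-3,6-dimethylocta-2,6-diene-1,8-diol from 2,5-hexanedione.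
- Forward: the C10 chain is made first and desymmetrised. One end becomes the oxetane, the other the epoxide and then the hydroperoxide. The only ring closure (the 1,2-dioxane) is step 10; the acid chain and the phenylalkyl chain follow.
- Stereochemistry: both centres come from Sharpless epoxidations with L-(+)-diethyl tartrate. C3 is set by inversion when H2O2 opens the second epoxide. C6 is carried with retention from the first epoxide into the oxetane and inverted once in the ring closure.

Key step: step 10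

Remark: the 1,2-diol of 12 and 13 is carried unprotected, on the premise that the hydroperoxide and not the hindered secondary hydroxyl captures the activated oxetane; ethereal H2O2 and all peroxides are handled cold and on small scale.

**Route**

Step 1
Reactants: 1 2,5-hexanedione; 2 triethyl phosphonoacetate (2 equiv)
Product: 3 diethyl (2E,6E)-3,6-dimethylocta-2,6-dienedioate
Conditions: NaH, THF, 0 °C → reflux; (2E,6E) isomer separated by chromatography
Reagents that add atoms: none
Why: A double Horner–Wadsworth–Emmons olefination of the two methyl ketones should favour the E-enoate at each end, and the minor Z-containing isomers can be removed at this stage.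

Step 2
Reactants: 3 diethyl (2E,6E)-3,6-dimethylocta-2,6-dienedioate
Product: 4 (2E,6E)-3,6-dimethylocta-2,6-diene-1,8-diol
Conditions: i-Bu2AlH, CH2Cl2, −78 → 0 °C
Reagents that add atoms: none
Why: 1,2-Reduction of both enoates by the aluminium hydride should give the bis-allylic alcohol without touching the alkene geometry.

Step 3
Reactants: 4 (2E,6E)-3,6-dimethylocta-2,6-diene-1,8-diol
Product: 5 (2E,6E)-8-[(tert-butyldiphenylsilyl)oxy]-3,6-dimethylocta-2,6-dien-1-ol
Conditions: NaH (1.0 equiv), THF, 0 °C; then TBDPSCl (1.0 equiv), rt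
Reagents that add atoms: tert-butyl(chloro)diphenylsilane, CC(C)(C)[Si](Cl)(c1ccccc1)c1ccccc1
Why: Silylation of the monosodium alkoxide of a symmetrical diol (Williamson-type O-silylation) should give mainly the mono-ether, which desymmetrises the chain; unreacted diol is recycled.

Step 4
Reactants: 5 (2E,6E)-8-[(tert-butyldiphenylsilyl)oxy]-3,6-dimethylocta-2,6-dien-1-ol
Product: 6 [(2S,3S)-3-{(3E)-5-[(tert-butyldiphenylsilyl)oxy]-3-methylpent-3-en-1-yl}-3-methyloxiran-2-yl]methanol
Conditions: Ti(Oi-Pr)4 (10 mol%), L-(+)-diethyl tartrate (12 mol%), t-BuOOH, 4 Å molecular sieves, CH2Cl2, −20 °C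
Reagents that add atoms: tert-butyl hydroperoxide, CC(C)(C)OO
Why: In the Sharpless asymmetric epoxidation only the free allylic alcohol binds the titanium tartrate, and an (E)-3-methylalk-2-en-1-ol of the geraniol type should give the (2S,3S)-epoxide with L-(+)-tartrate by reagent control; this fixes the carbon that becomes C6.

Step 5
Reactants: 6 [(2S,3S)-3-{(3E)-5-[(tert-butyldiphenylsilyl)oxy]-3-methylpent-3-en-1-yl}-3-methyloxiran-2-yl]methanol
Product: 7 (3S,6E)-8-[(tert-butyldiphenylsilyl)oxy]-3,6-dimethyloct-6-ene-1,3-diol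
Conditions: NaAlH2(OCH2CH2OMe)2, THF, 0 °C → rt
Reagents that add atoms: none
Why: Hydroxyl-directed hydride delivery to C2 of a 2,3-epoxy alcohol (regioselective reductive epoxide opening) should give the 1,3-diol; the tertiary C–O bond is not touched, so the carbinol keeps its configuration.

Step 6
Reactants: 7 (3S,6E)-8-[(tert-butyldiphenylsilyl)oxy]-3,6-dimethyloct-6-ene-1,3-diol
Product: 9 tert-butyl({(2E)-3-methyl-5-[(2S)-2-methyloxetan-2-yl]pent-2-en-1-yl}oxy)diphenylsilane, via primary tosylate 8 (not isolated)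
Conditions: n-BuLi (1.0 equiv), THF, 0 °C; TsCl (1.0 equiv); n-BuLi (1.05 equiv), 0 → 60 °C
Reagents that add atoms: 4-methylbenzenesulfonyl chloride, Cc1ccc(cc1)S(Cl)(=O)=O (its tosyl group stands in 8 and leaves again on ring closure)
Why: Sulfonylation of the primary alkoxide followed by intramolecular Williamson etherification (4-exo-tet) by the tertiary alkoxide should close the oxetane with retention at the quaternary carbon, because only the primary C–O bond is exchanged.

Step 7
Reactants: 9 tert-butyl({(2E)-3-methyl-5-[(2S)-2-methyloxetan-2-yl]pent-2-en-1-yl}oxy)diphenylsilane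
Product: 10 (2E)-3-methyl-5-[(2S)-2-methyloxetan-2-yl]pent-2-en-1-ol
Conditions: Bu4NF, THF, 0 °C → rt
Reagents that add atoms: none
Why: Fluoride-induced desilylation cleaves the Si–O bond, and the oxetane is inert to fluoride and mild base.

Step 8
Reactants: 10 (2E)-3-methyl-5-[(2S)-2-methyloxetan-2-yl]pent-2-en-1-ol
Product: 11 [(2S,3S)-3-methyl-3-{2-[(2S)-2-methyloxetan-2-yl]ethyl}oxiran-2-yl]methanol
Conditions: Ti(Oi-Pr)4 (10 mol%), L-(+)-diethyl tartrate (12 mol%), t-BuOOH, 4 Å molecular sieves, CH2Cl2, −20 °C; non-acidic work-up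
Reagents that add atoms: tert-butyl hydroperoxide, CC(C)(C)OO
Why: A second Sharpless asymmetric epoxidation with the same tartrate should give the (2S,3S)-epoxide by reagent control, and the catalytic titanium alkoxide at −20 °C is too weak a Lewis acid to open the oxetane.

Step 9
Reactants: 11 [(2S,3S)-3-methyl-3-{2-[(2S)-2-methyloxetan-2-yl]ethyl}oxiran-2-yl]methanol
Product: 12 (2S,3R)-3-hydroperoxy-3-methyl-5-[(2S)-2-methyloxetan-2-yl]pentane-1,2-diol
Conditions: H2O2 (anhydrous, in Et2O), H3PMo12O40 (2 mol%), Et2O, 0 °C, stopped at consumption of 11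
Reagents that add atoms: hydrogen peroxide, OO
Why: In the molybdenum-catalysed perhydrolysis of a trisubstituted epoxide, H2O2 should attack the tertiary epoxide carbon anti to the oxygen (Markovnikov regiochemistry with inversion), turning the (3S)-epoxide carbon into the (3R)-hydroperoxide while C2 keeps its oxygen; the epoxide, activated through its neighbouring hydroxyl, should react ahead of the oxetane.

Step 10
Reactants: 12 (2S,3R)-3-hydroperoxy-3-methyl-5-[(2S)-2-methyloxetan-2-yl]pentane-1,2-diol
Product: 13 (1S)-1-[(3R,6R)-6-(2-hydroxyethyl)-3,6-dimethyl-1,2-dioxan-3-yl]ethane-1,2-diol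
Conditions: Yb(OTf)3 (10 mol%), Et2O/CH2Cl2, −20 → 0 °C
Reagents that add atoms: none
Why: The lanthanide triflate binds the oxetane oxygen and the terminal oxygen of the C3 hydroperoxide attacks the quaternary oxetane carbon from the rear, so the C6–O1 bond forms as the four-ring C–O bond breaks and its oxygen is left as the 2-hydroxyethyl arm. The closest known reaction type is the Lewis-acid-promoted opening of 2,2-disubstituted oxetanes at the more substituted carbon by hydrogen peroxide or hydroperoxides, including the intramolecular closure of tethered hydroperoxides to 1,2-dioxolanes and 1,2-dioxanes. The 1,2-dioxane closes in the 6-exo-tet mode, driven by release of the oxetane strain. C6 is set by stereospecific inversion of the (S)-oxetane carbon, whose configuration came from the first Sharpless epoxide, while C3 and the carbinol carbon are not touched. The step needs backside displacement and not ionisation to a free tertiary cation, which the ethereal solvent, the low temperature and the intramolecular delivery favour; it also needs attack by the hydroperoxide and not by the diol hydroxyls, which the α-effect and the lower steric demand of the terminal peroxide oxygen, compared with the neopentyl-type secondary hydroxyl, should secure.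

Step 11
Reactants: 13 (1S)-1-[(3R,6R)-6-(2-hydroxyethyl)-3,6-dimethyl-1,2-dioxan-3-yl]ethane-1,2-diol
Product: 14 (3R,6R)-6-(2-hydroxyethyl)-3,6-dimethyl-1,2-dioxane-3-carbaldehyde
Conditions: NaIO4, THF/pH 7 phosphate buffer, 0 °C; used at once
Reagents that add atoms: none
Why: Periodate glycol cleavage (Malaprade reaction) acts only on the vicinal diol, leaving the isolated primary alcohol and the dialkyl peroxide; the aldehyde sits on a quaternary carbon, so C3 cannot epimerise.

Step 12
Reactants: 14 (3R,6R)-6-(2-hydroxyethyl)-3,6-dimethyl-1,2-dioxane-3-carbaldehyde; 15 methyl (triphenylphosphoranylidene)acetate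
Product: 16 methyl (2E)-3-[(3R,6R)-6-(2-hydroxyethyl)-3,6-dimethyl-1,2-dioxan-3-yl]prop-2-enoate
Conditions: CH2Cl2, rt
Reagents that add atoms: none
Why: A Wittig reaction with a stabilised ylide runs under neutral conditions that tolerate the free hydroxyl and the peroxide and should give the (E)-enoate.

Step 13
Reactants: 16 methyl (2E)-3-[(3R,6R)-6-(2-hydroxyethyl)-3,6-dimethyl-1,2-dioxan-3-yl]prop-2-enoate
Product: 17 methyl (2E)-3-[(3R,6R)-3,6-dimethyl-6-(2-oxoethyl)-1,2-dioxan-3-yl]prop-2-enoate
Conditions: Dess–Martin periodinane, CH2Cl2, 0 °C → rt; used at once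
Reagents that add atoms: none
Why: Dess–Martin oxidation converts the primary alcohol into the aldehyde under near-neutral conditions that leave the peroxide and the enoate alone.

Step 14
Reactants: 18 (6-bromohexyl)benzene
Product: 19 triphenyl(6-phenylhexyl)phosphonium bromide
Conditions: PPh3, MeCN, reflux
Reagents that add atoms: triphenylphosphine, c1ccc(cc1)P(c1ccccc1)c1ccccc1
Why: SN2 quaternisation of triphenylphosphine by a primary bromide gives the Wittig salt.

Step 15
Reactants: 17 methyl (2E)-3-[(3R,6R)-3,6-dimethyl-6-(2-oxoethyl)-1,2-dioxan-3-yl]prop-2-enoate; 19 triphenyl(6-phenylhexyl)phosphonium bromide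
Product: 21 methyl (2E)-3-{(3R,6R)-3,6-dimethyl-6-[(2Z)-8-phenyloct-2-en-1-yl]-1,2-dioxan-3-yl}prop-2-enoate, via phosphorus ylide 20 (not isolated)
Conditions: 19, NaN(SiMe3)2 (1.05 equiv), THF, 0 °C; then 17, −78 → 0 °C
Reagents that add atoms: none
Why: In this Wittig reaction, addition of a non-stabilised ylide to the aldehyde at −78 °C should outrun both enolisation and attack on the hindered enoate; the expected (Z)-geometry is of no consequence, since the alkene is reduced next.

Step 16
Reactants: 21 methyl (2E)-3-{(3R,6R)-3,6-dimethyl-6-[(2Z)-8-phenyloct-2-en-1-yl]-1,2-dioxan-3-yl}prop-2-enoate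
Product: 22 methyl 3-[(3R,6S)-3,6-dimethyl-6-(8-phenyloctyl)-1,2-dioxan-3-yl]propanoate
Conditions: KO2CN=NCO2K (excess, in portions), AcOH, MeOH/CH2Cl2, 0 °C → rt
Reagents that add atoms: none
Why: Diimide reduction transfers H2 to both C=C bonds in a concerted syn fashion and, unlike catalytic hydrogenation, leaves the O–O bond intact.

Step 17
Reactants: 22 methyl 3-[(3R,6S)-3,6-dimethyl-6-(8-phenyloctyl)-1,2-dioxan-3-yl]propanoate
Product: 23 3-[(3R,6S)-3,6-dimethyl-6-(8-phenyloctyl)-1,2-dioxan-3-yl]propanoic acid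
Conditions: LiOH, THF/H2O, 0 °C → rt; then 1 M HCl to pH 3
Reagents that add atoms: lithium hydroxide, [Li+].[OH-] (the hydroxide oxygen ends in the carboxyl group)
Why: Saponification of the methyl ester is safe here because both peroxide carbons are fully substituted, so base-induced (Kornblum–DeLaMare) cleavage of the dioxane is not possible.

**Compound list**

1 | 2,5-hexanedione | CC(=O)CCC(C)=O | starting material
2 | triethyl phosphonoacetate | CCOC(=O)CP(=O)(OCC)OCC | starting material
3 | diethyl (2E,6E)-3,6-dimethylocta-2,6-dienedioate | CCOC(=O)/C=C(\C)CC/C(C)=C/C(=O)OCC | intermediate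
4 | (2E,6E)-3,6-dimethylocta-2,6-diene-1,8-diol | OC/C=C(\C)CC/C(C)=C/CO | intermediate
5 | (2E,6E)-8-[(tert-butyldiphenylsilyl)oxy]-3,6-dimethylocta-2,6-dien-1-ol | OC/C=C(\C)CC/C(C)=C/CO[Si](c1ccccc1)(c1ccccc1)C(C)(C)C | intermediate
6 | [(2S,3S)-3-{(3E)-5-[(tert-butyldiphenylsilyl)oxy]-3-methylpent-3-en-1-yl}-3-methyloxiran-2-yl]methanol | OC[C@@H]1O[C@@]1(C)CC/C(C)=C/CO[Si](c1ccccc1)(c1ccccc1)C(C)(C)C | intermediate
7 | (3S,6E)-8-[(tert-butyldiphenylsilyl)oxy]-3,6-dimethyloct-6-ene-1,3-diol | OCC[C@@](C)(O)CC/C(C)=C/CO[Si](c1ccccc1)(c1ccccc1)C(C)(C)C | intermediate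
8 | (3S,6E)-8-[(tert-butyldiphenylsilyl)oxy]-3-hydroxy-3,6-dimethyloct-6-en-1-yl 4-methylbenzenesulfonate | Cc1ccc(cc1)S(=O)(=O)OCC[C@@](C)(O)CC/C(C)=C/CO[Si](c1ccccc1)(c1ccccc1)C(C)(C)C | intermediate
9 | tert-butyl({(2E)-3-methyl-5-[(2S)-2-methyloxetan-2-yl]pent-2-en-1-yl}oxy)diphenylsilane | C[C@@]1(CCO1)CC/C(C)=C/CO[Si](c1ccccc1)(c1ccccc1)C(C)(C)C | intermediate
10 | (2E)-3-methyl-5-[(2S)-2-methyloxetan-2-yl]pent-2-en-1-ol | C[C@@]1(CCO1)CC/C(C)=C/CO | intermediate
11 | [(2S,3S)-3-methyl-3-{2-[(2S)-2-methyloxetan-2-yl]ethyl}oxiran-2-yl]methanol | C[C@@]1(CCO1)CC[C@]2(C)O[C@H]2CO | intermediate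
12 | (2S,3R)-3-hydroperoxy-3-methyl-5-[(2S)-2-methyloxetan-2-yl]pentane-1,2-diol | C[C@@]1(CCO1)CC[C@](C)([C@@H](O)CO)OO | intermediate
13 | (1S)-1-[(3R,6R)-6-(2-hydroxyethyl)-3,6-dimethyl-1,2-dioxan-3-yl]ethane-1,2-diol | C[C@]1(CCO)CC[C@](C)([C@@H](O)CO)OO1 | intermediate
14 | (3R,6R)-6-(2-hydroxyethyl)-3,6-dimethyl-1,2-dioxane-3-carbaldehyde | C[C@]1(CCO)CC[C@](C)(C=O)OO1 | intermediate
15 | methyl (triphenylphosphoranylidene)acetate | COC(=O)C=P(c1ccccc1)(c1ccccc1)c1ccccc1 | starting material
16 | methyl (2E)-3-[(3R,6R)-6-(2-hydroxyethyl)-3,6-dimethyl-1,2-dioxan-3-yl]prop-2-enoate | C[C@]1(CCO)CC[C@](C)(/C=C/C(=O)OC)OO1 | intermediate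
17 | methyl (2E)-3-[(3R,6R)-3,6-dimethyl-6-(2-oxoethyl)-1,2-dioxan-3-yl]prop-2-enoate | C[C@]1(CC=O)CC[C@](C)(/C=C/C(=O)OC)OO1 | intermediate
18 | (6-bromohexyl)benzene | BrCCCCCCc1ccccc1 | starting material
19 | triphenyl(6-phenylhexyl)phosphonium bromide | [Br-].c1ccc(cc1)CCCCCC[P+](c1ccccc1)(c1ccccc1)c1ccccc1 | intermediate
20 | triphenyl(6-phenylhexylidene)-λ5-phosphane | C(CCCCCc1ccccc1)=P(c1ccccc1)(c1ccccc1)c1ccccc1 | intermediate
21 | methyl (2E)-3-{(3R,6R)-3,6-dimethyl-6-[(2Z)-8-phenyloct-2-en-1-yl]-1,2-dioxan-3-yl}prop-2-enoate | C[C@]1(C/C=C\CCCCCc2ccccc2)CC[C@](C)(/C=C/C(=O)OC)OO1 | intermediate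
22 | methyl 3-[(3R,6S)-3,6-dimethyl-6-(8-phenyloctyl)-1,2-dioxan-3-yl]propanoate | C[C@]1(CCCCCCCCc2ccccc2)CC[C@](C)(CCC(=O)OC)OO1 | intermediate
23 | 3-[(3R,6S)-3,6-dimethyl-6-(8-phenyloctyl)-1,2-dioxan-3-yl]propanoic acid | C[C@]1(CCCCCCCCc2ccccc2)CC[C@](C)(CCC(=O)O)OO1 | target

**Step count**

Total: 17 steps. Longest linear sequence: 16 steps (steps 1–13 and 15–17); step 14 is a one-step side branch.

**Steps most likely to fail**

Step 9. External H2O2 may open the oxetane in competition with the epoxide, the oxetane oxygen may take part in the opening of the activated epoxide, or the tertiary epoxide carbon may ionise so that the inversion is not clean. The fallback sets out from 11 and comes back at 13. The peroxide is installed and the ring closed in one flask, with a small excess of ethereal H2O2 and Yb(OTf)3 in Et2O at −20 → 0 °C under dilution, so that it no longer matters which strained ring is opened first. If the epoxide opens first, 12 forms and closes as in step 10. If the oxetane opens first at its quaternary carbon (the known intermolecular perhydrolysis of 2,2-disubstituted oxetanes, with inversion), the product is [(2S,3S)-3-[(3R)-3-hydroperoxy-5-hydroxy-3-methylpentyl]-3-methyloxiran-2-yl]methanol F1. Its tethered hydroperoxide then opens the epoxide at the tertiary carbon (6-exo, inversion). Both channels invert each carbon once and should therefore deliver the same dioxane 13.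

Step 10. A diol hydroxyl may capture the activated oxetane in place of the hydroperoxide (closure to a tetrahydropyran), the oxetane may ionise to a free tertiary cation with erosion at C6, or the β-hydroxy hydroperoxide may fragment under the Lewis acid. The fallback sets out from 11 and comes back at 13. The primary hydroxyl is first silylated (TBDPSCl, imidazole, DMF) to tert-butyl{[(2S,3S)-3-methyl-3-{2-[(2S)-2-methyloxetan-2-yl]ethyl}oxiran-2-yl]methoxy}diphenylsilane F2. Perhydrolysis as in step 9 gives (2S,3R)-1-[(tert-butyldiphenylsilyl)oxy]-3-hydroperoxy-3-methyl-5-[(2S)-2-methyloxetan-2-yl]pentan-2-ol F3. The only remaining hydroxyl is now shielded by the quaternary carbon and the bulky silyloxymethyl group. Closure with Yb(OTf)3 as in step 10 gives (1S)-2-[(tert-butyldiphenylsilyl)oxy]-1-[(3R,6R)-6-(2-hydroxyethyl)-3,6-dimethyl-1,2-dioxan-3-yl]ethan-1-ol F4, and Bu4NF in THF then frees 13.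

Step 15. The basic ylide may enolise the β-peroxy aldehyde, after which β-elimination opens the dioxane, or the ylide may add in conjugate fashion to the enoate. The fallback sets out from 16 and comes back at 22. It reverses the polarity of the olefination, so that the carbanion sits on the peroxide fragment, where no β-leaving group is available, and the enolisable aldehyde is avoided.

- A Mitsunobu thioetherification of 16 with 1-phenyl-1H-tetrazole-5-thiol (PPh3, diisopropyl azodicarboxylate, THF, 0 °C) gives methyl (2E)-3-[(3R,6R)-3,6-dimethyl-6-{2-[(1-phenyl-1H-tetrazol-5-yl)sulfanyl]ethyl}-1,2-dioxan-3-yl]prop-2-enoate F5.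
- Oxidation with H2O2 and (NH4)6Mo7O24 in EtOH gives methyl (2E)-3-[(3R,6R)-3,6-dimethyl-6-{2-[(1-phenyl-1H-tetrazol-5-yl)sulfonyl]ethyl}-1,2-dioxan-3-yl]prop-2-enoate F6.
- A Julia–Kocienski olefination with commercial 6-phenylhexanal (KN(SiMe3)2 added to the premixed partners, THF, −78 °C) gives methyl (2E)-3-{(3R,6R)-3,6-dimethyl-6-[(2E)-8-phenyloct-2-en-1-yl]-1,2-dioxan-3-yl}prop-2-enoate F7.
- Diimide reduction as in step 16 converts F7 into 22.

**Further compounds**

F1 | step 9 | [(2S,3S)-3-[(3R)-3-hydroperoxy-5-hydroxy-3-methylpentyl]-3-methyloxiran-2-yl]methanol | C[C@](OO)(CCO)CC[C@]1(C)O[C@H]1CO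
F2 | step 10 | tert-butyl{[(2S,3S)-3-methyl-3-{2-[(2S)-2-methyloxetan-2-yl]ethyl}oxiran-2-yl]methoxy}diphenylsilane | C[C@@]1(CCO1)CC[C@]2(C)O[C@H]2CO[Si](c3ccccc3)(c3ccccc3)C(C)(C)C
F3 | step 10 | (2S,3R)-1-[(tert-butyldiphenylsilyl)oxy]-3-hydroperoxy-3-methyl-5-[(2S)-2-methyloxetan-2-yl]pentan-2-ol | C[C@@]1(CCO1)CC[C@](C)([C@@H](O)CO[Si](c2ccccc2)(c2ccccc2)C(C)(C)C)OO
F4 | step 10 | (1S)-2-[(tert-butyldiphenylsilyl)oxy]-1-[(3R,6R)-6-(2-hydroxyethyl)-3,6-dimethyl-1,2-dioxan-3-yl]ethan-1-ol | C[C@]1(CCO)CC[C@](C)([C@@H](O)CO[Si](c2ccccc2)(c2ccccc2)C(C)(C)C)OO1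
F5 | step 15 | methyl (2E)-3-[(3R,6R)-3,6-dimethyl-6-{2-[(1-phenyl-1H-tetrazol-5-yl)sulfanyl]ethyl}-1,2-dioxan-3-yl]prop-2-enoate | C[C@]1(CCSc2nnnn2-c2ccccc2)CC[C@](C)(/C=C/C(=O)OC)OO1
F6 | step 15 | methyl (2E)-3-[(3R,6R)-3,6-dimethyl-6-{2-[(1-phenyl-1H-tetrazol-5-yl)sulfonyl]ethyl}-1,2-dioxan-3-yl]prop-2-enoate | C[C@]1(CCS(=O)(=O)c2nnnn2-c2ccccc2)CC[C@](C)(/C=C/C(=O)OC)OO1
F7 | step 15 | methyl (2E)-3-{(3R,6R)-3,6-dimethyl-6-[(2E)-8-phenyloct-2-en-1-yl]-1,2-dioxan-3-yl}prop-2-enoate | C[C@]1(C/C=C/CCCCCc2ccccc2)CC[C@](C)(/C=C/C(=O)OC)OO1
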